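**Strategy.** The cyclohexane core (ring A, C5–C10 in elemanolide numbering) is cut at C5–C6 and C9–C10. Its oxygens on C6 and C9 and the trans carbon branches on C5 (C4) and C10 (C1, beside the C14 methyl) map onto an E,E-1,4-bis(silyloxy)butadiene and an E-configured formyl methacrylate. One catalytic enantioselective endo Diels–Alder reaction joins these two achiral fragments, closes ring A and sets C5, C6, C9 and the quaternary C10 together. The C9 oxygen then relays its configuration: a Claisen rearrangement carries C11 to C7, dihydroxylation rebuilds the C8/C9 diol, and a twofold aldehyde methylenation with lactol oxidation completes the target.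

Key step: step 3

Remark on naming: ring carbons keep the elemanolide numbers C5–C10 in all intermediates (C1/C2 = epoxide carbons, C3/C4/C15 = acrolein unit, C11/C12/C13 = lactone carbons); β is the ring face that carries the C10 methyl group, α the opposite face.

Assumption: the facial sense of the oxazaborolidinium catalyst in step 3 is taken from its usual formyl C–H···O binding model and written for the (S)-catalyst; should the antipode of 8 form, the (R)-catalyst is used with no other change.

**Step 1**
Reactants: 1 (1E,3E)-buta-1,3-diene-1,4-diyl diacetate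
Product: 3 (1E,3E)-1,4-bis(tert-butyldimethylsilyloxy)buta-1,3-diene, via dilithium dienediolate 2 (not isolated)
Conditions: MeLi (4 equiv), DME, −20 to 0 °C; then TBSCl, DMPU, −78 °C to rt
Reagents that add atoms: tert-butyldimethylsilyl chloride CC(C)(C)[Si](C)(C)Cl
Why: Cleavage of both enol acetates by MeLi (enol ester to lithium enolate exchange) keeps the E,E geometry, and O-silylation of the dienediolate gives the bis(silyl dienol ether); no stereocentre is formed.

**Step 2**
Reactants: 4 ethyl 2-(triphenylphosphoranylidene)propanoate; 5 2,2-dimethoxyacetaldehyde (60% aqueous solution)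
Product: 7 ethyl (E)-2-methyl-4-oxobut-2-enoate, via acetal ester 6 (not isolated)
Conditions: CH2Cl2, rt; then 2 M HCl, THF, rt
Reagents that add atoms: water O
Why: Wittig olefination with the stabilised ylide gives the E-trisubstituted enoate (ester trans to the acetal carbon), and dilute acid then hydrolyses the dimethyl acetal to the aldehyde.

**Step 3**
Reactants: 3 (1E,3E)-1,4-bis(tert-butyldimethylsilyloxy)buta-1,3-diene; 7 ethyl (E)-2-methyl-4-oxobut-2-enoate
Product: 8 ethyl (1S,2S,5R,6S)-2,5-bis(tert-butyldimethylsilyloxy)-6-formyl-1-methylcyclohex-3-ene-1-carboxylate (6β-OTBS, 5β-CHO, 10β-CH3, 9β-OTBS all cis; 10α-CO2Et)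
Conditions: (S)-3,3-diphenyl-1-(o-tolyl)tetrahydro-1H,3H-pyrrolo[1,2-c][1,3,2]oxazaborole (C24H24BNO, 20 mol %), Tf2NH (18 mol %), CH2Cl2, −78 to −40 °C
Reagents that add atoms: none
Why: The protonated oxazaborolidine binds the formyl oxygen of 7, and diene 3 adds to C5=C10 in a concerted, asynchronous, suprafacial [4+2] cycloaddition of normal electron demand. The closest known reaction type is the chiral oxazaborolidinium-catalysed Diels–Alder reaction of 2-enals with silyloxy dienes. Ring A is closed intermolecularly through one six-membered boat-like transition state that forms C5–C6 and C9–C10. C6 and C9 come out cis because 3 is E,E; C5 and C10 keep the E geometry of 7 (C4 formyl trans to the C1 ester, cis to the methyl); the endo position of the complexed formyl group places it cis to both silyloxy groups; the catalyst shields one face of the bound enal and so fixes the absolute configuration of all four centres. The step needs endo selectivity, which rests on the Lewis acid-bound aldehyde carrying the endo preference while the ester on the methyl-bearing carbon goes exo, and C=C over C=O chemoselectivity, which the doubly activated alkene secures; regioselectivity is not an issue because 3 is symmetric.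

**Step 4**
Reactants: 8 cycloadduct aldehyde
Product: 9 enol ether (C4 aldehyde of 8 homologated to CH=CH–OMe; E/Z mixture)
Conditions: (methoxymethyl)triphenylphosphonium chloride, KN(SiMe3)2, THF, −78 to 0 °C
Reagents that add atoms: (methoxymethyl)triphenylphosphonium chloride COC[P+](c1ccccc1)(c1ccccc1)c1ccccc1.[Cl-]
Why: Wittig olefination with methoxymethylenetriphenylphosphorane homologates the C4 aldehyde at low temperature, where the neopentyl C1 ester is inert and C5 is not epimerised; the enol ether geometry is irrelevant.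

**Step 5**
Reactants: 9 enol ether ester
Product: 10 chloromethyl ketone (C1 ester of 9 replaced by C(=O)CH2Cl)
Conditions: ICH2Cl, MeLi·LiBr, THF, −78 °C; then AcOH, −78 °C
Reagents that add atoms: chloroiodomethane ClCI
Why: Acylation of in situ chloromethyllithium by the ester: the lithium hemiketal formed at −78 °C survives until the cold acid quench, so a single addition gives the chloromethyl ketone.

**Step 6**
Reactants: 10 chloromethyl ketone
Product: 12 epoxide (1R; both silyl ethers kept), via chlorohydrin 11 (not isolated)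
Conditions: (R)-1-methyl-3,3-diphenyltetrahydro-1H,3H-pyrrolo[1,2-c][1,3,2]oxazaborole (C18H20BNO, 20 mol %), catecholborane, toluene, −78 to −40 °C; then K2CO3, MeOH, rt
Reagents that add atoms: none
Why: CBS reduction: the catalyst differentiates the tert-alkyl group (large) from CH2Cl (small) and delivers hydride under reagent control to give the R carbinol at C1; base then closes the epoxide by intramolecular Williamson displacement at C2 with retention at C1.

**Step 7**
Reactants: 12 bis(silyl ether) epoxide
Product: 13 epoxy diol (6β-OH and 9β-OH)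
Conditions: Bu4NF, THF, 0 °C to rt
Reagents that add atoms: none
Why: Fluoride-induced desilylation frees both allylic alcohols; the epoxide and the enol ether are stable to Bu4NF.

**Step 8**
Reactants: 13 epoxy diol
Product: 14 C6 isobutyrate (9β-OH free)
Conditions: i-PrCOCl (1.05 equiv), pyridine, CH2Cl2, −30 °C
Reagents that add atoms: isobutyryl chloride CC(C)C(Cl)=O
Why: Site-selective esterification: the C9 hydroxyl is neopentylic (next to quaternary C10) and should react much more slowly than the C6 hydroxyl, so one equivalent of the branched acid chloride at low temperature acylates C6.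

**Step 9**
Reactants: 14 C6 isobutyrate
Product: 16 C12 aldehyde (7β-CH2CHO; alkene now C8=C9), via vinyl ether 15 (not isolated)
Conditions: vinyl acetate, [Ir(cod)Cl]2 (2 mol %), Na2CO3, toluene, 100 °C; then 150 °C, sealed tube
Reagents that add atoms: vinyl acetate C=COC(C)=O
Why: Iridium-catalysed transvinylation of the C9 alcohol followed by thermal Claisen rearrangement: the [3,3] shift is suprafacial, so the β-oriented C9–O bond is traded for a β C7–C11 bond (sets C7) and the alkene moves to C8=C9.

**Step 10**
Reactants: 16 enol ether aldehyde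
Product: 17 dialdehyde (5β-CH2CHO and 7β-CH2CHO)
Conditions: oxalic acid (5% aq.), THF, 0 °C to rt
Reagents that add atoms: water O
Why: Acid-catalysed enol ether hydrolysis: C-protonation of the enol ether is far faster than opening of the monosubstituted epoxide at this acidity.

**Step 11**
Reactants: 17 dialdehyde
Product: 19 trans-fused lactol (C12 hemiacetal on 8α-O; 9α-OH; anomer mixture), via dihydroxy dialdehyde 18 (not isolated)
Conditions: OsO4 (5 mol %), NMO, acetone–H2O, 0 °C to rt
Reagents that add atoms: N-methylmorpholine N-oxide C[N+]1([O-])CCOCC1; water O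
Why: Upjohn dihydroxylation: OsO4 should add to C8=C9 from the α face, opposite the pseudoaxial C10 methyl, the axial C6 ester and the C7 side chain, which sets C8 and C9; the C8 hydroxyl then closes the five-membered lactol on the C12 aldehyde.

**Step 12**
Reactants: 19 lactol aldehyde
Product: 20 bis-methylenated lactol (C11=C13 and C4=C15 in place)
Conditions: 37% aq. HCHO, pyrrolidine (20 mol %), propionic acid (20 mol %), i-PrOH, 45 °C
Reagents that add atoms: formaldehyde C=O
Why: Amine-catalysed Mannich condensation with formaldehyde followed by elimination (α-methylenation of aldehydes) acts on the free C3 aldehyde and, through its open hydroxy aldehyde form, on the lactol.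

**Step 13**
Reactants: 20 bis-methylenated lactol
Product: 21 CNP0496100.1
Conditions: activated MnO2, CH2Cl2, rt
Reagents that add atoms: none
Why: MnO2 oxidises the allylic hemiacetal to the α-methylene lactone, while the non-allylic secondary C9 alcohol, the enal and the epoxide should not be touched.

**Compound list**

1 | (1E,3E)-buta-1,3-diene-1,4-diyl diacetate | CC(=O)O/C=C/C=C/OC(C)=O | starting material
2 | dilithium (1E,3E)-buta-1,3-diene-1,4-diolate | [Li+].[Li+].[O-]/C=C/C=C/[O-] | intermediate
3 | (1E,3E)-1,4-bis(tert-butyldimethylsilyloxy)buta-1,3-diene | CC(C)(C)[Si](C)(C)O/C=C/C=C/O[Si](C)(C)C(C)(C)C | intermediate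
4 | ethyl 2-(triphenylphosphoranylidene)propanoate | CCOC(=O)C(C)=P(c1ccccc1)(c1ccccc1)c1ccccc1 | starting material
5 | 2,2-dimethoxyacetaldehyde | COC(OC)C=O | starting material
6 | ethyl (E)-4,4-dimethoxy-2-methylbut-2-enoate | CCOC(=O)/C(C)=C/C(OC)OC | intermediate
7 | ethyl (E)-2-methyl-4-oxobut-2-enoate | CCOC(=O)/C(C)=C/C=O | intermediate
8 | ethyl (1S,2S,5R,6S)-2,5-bis(tert-butyldimethylsilyloxy)-6-formyl-1-methylcyclohex-3-ene-1-carboxylate | O=C[C@@H]1[C@H](O[Si](C)(C)C(C)(C)C)C=C[C@H](O[Si](C)(C)C(C)(C)C)[C@@]1(C)C(=O)OCC | intermediate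
9 | enol ether: 6-(2-methoxyvinyl) analogue of 8, E/Z mixture | COC=C[C@@H]1[C@H](O[Si](C)(C)C(C)(C)C)C=C[C@H](O[Si](C)(C)C(C)(C)C)[C@@]1(C)C(=O)OCC | intermediate
10 | chloromethyl ketone: C1 ester of 9 replaced by chloroacetyl | COC=C[C@@H]1[C@H](O[Si](C)(C)C(C)(C)C)C=C[C@H](O[Si](C)(C)C(C)(C)C)[C@@]1(C)C(=O)CCl | intermediate
11 | (1R)-chlorohydrin of 10 | COC=C[C@@H]1[C@H](O[Si](C)(C)C(C)(C)C)C=C[C@H](O[Si](C)(C)C(C)(C)C)[C@@]1(C)[C@@H](O)CCl | intermediate
12 | (1R)-epoxide, 6β,9β-bis(silyl ether) | COC=C[C@@H]1[C@H](O[Si](C)(C)C(C)(C)C)C=C[C@H](O[Si](C)(C)C(C)(C)C)[C@@]1(C)[C@@H]2CO2 | intermediate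
13 | epoxy diol, 6β-OH and 9β-OH | COC=C[C@@H]1[C@H](O)C=C[C@H](O)[C@@]1(C)[C@@H]2CO2 | intermediate
14 | C6 isobutyrate, 9β-OH free | COC=C[C@@H]1[C@H](OC(=O)C(C)C)C=C[C@H](O)[C@@]1(C)[C@@H]2CO2 | intermediate
15 | C9 vinyl ether of 14 | COC=C[C@@H]1[C@H](OC(=O)C(C)C)C=C[C@H](OC=C)[C@@]1(C)[C@@H]2CO2 | intermediate
16 | Claisen aldehyde: 7β-CH2CHO, C8=C9 alkene | COC=C[C@@H]1[C@H](OC(=O)C(C)C)[C@H](CC=O)C=C[C@@]1(C)[C@@H]2CO2 | intermediate
17 | dialdehyde: 5β-CH2CHO and 7β-CH2CHO | O=CC[C@@H]1[C@H](OC(=O)C(C)C)[C@H](CC=O)C=C[C@@]1(C)[C@@H]2CO2 | intermediate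
18 | 8α,9α-dihydroxy dialdehyde | O=CC[C@@H]1[C@H](OC(=O)C(C)C)[C@H](CC=O)[C@@H](O)[C@@H](O)[C@@]1(C)[C@@H]2CO2 | intermediate
19 | trans-fused lactol with 9α-OH and C3 aldehyde, anomer mixture | C1C(O)O[C@@H]2[C@@H]1[C@@H](OC(=O)C(C)C)[C@@H](CC=O)[C@](C)([C@@H]3CO3)[C@@H]2O | intermediate
20 | bis-methylenated lactol, anomer mixture | C=C1C(O)O[C@@H]2[C@@H]1[C@@H](OC(=O)C(C)C)[C@@H](C(=C)C=O)[C@](C)([C@@H]3CO3)[C@@H]2O | intermediate
21 | CNP0496100.1 | C=C1C(=O)O[C@@H]2[C@@H]1[C@@H](OC(=O)C(C)C)[C@@H](C(=C)C=O)[C@](C)([C@@H]1CO1)[C@@H]2O | target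

**Step count and risks**

Total step count: 13. Longest linear sequence: 12 steps (1 → 3 → 8 → … → 21, steps 1 and 3–13; the branch through 7 is equally long).

Steps most likely to fail:

1. Step 3 (key cycloaddition). Facial discrimination by the catalyst may be poor, or silyl transfer in a stepwise Mukaiyama–Michael pathway under the strong Lewis acid may divert the reaction. Fallback: setting out from 3 and 7, the two are heated without catalyst in toluene at 60 °C (thermal endo Diels–Alder reaction) to give the racemic cycloadduct F1. Steps 4 and 5 applied to it give the racemic enol ether F2 and the racemic chloromethyl ketone F3. The (R)-CBS reduction of step 6 then reduces both enantiomers to R carbinols, so that next to 11 the diastereomeric chlorohydrin F4 forms. Base closure gives 12 together with the diastereomeric epoxide F5 (same R configuration at C1, mirror-image ring), which is removed by chromatography. The route is rejoined at 12.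

2. Step 5 (chloromethyl ketone). Addition of the carbenoid to the neopentyl ester may be slower than carbenoid decomposition. Fallback: setting out from 9, i-Bu2AlH in CH2Cl2 at −78 °C reduces the ester to the neopentyl alcohol F6. Dess–Martin oxidation gives the aldehyde F7. Chloromethyllithium (ICH2Cl, MeLi·LiBr, −78 °C) adds to this much more electrophilic carbonyl to give the chlorohydrin F8 as a mixture of C1 epimers. A second Dess–Martin oxidation converges both epimers on 10, where the route is rejoined.

3. Step 12 (twofold methylenation). The closed lactol may enter the enamine cycle too slowly, so that only the C3 aldehyde is methylenated, or the hydroxy enals may oligomerise on prolonged heating. Fallback: setting out from 17, in which both aldehydes are free, the same formaldehyde/pyrrolidine/propionic acid conditions give the bis-enal F9. OsO4/NMO then dihydroxylates the only electron-rich alkene (C8=C9) from the α face and the C8 hydroxyl closes the lactol, which rejoins the route at 20.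

**Further compounds**

F1 | step 3 | racemic cycloadduct (8 and its enantiomer, 1:1) | O=C[C@@H]1[C@H](O[Si](C)(C)C(C)(C)C)C=C[C@H](O[Si](C)(C)C(C)(C)C)[C@@]1(C)C(=O)OCC.O=C[C@H]1[C@@H](O[Si](C)(C)C(C)(C)C)C=C[C@@H](O[Si](C)(C)C(C)(C)C)[C@]1(C)C(=O)OCC
F2 | step 3 | racemic enol ether (9 and its enantiomer, 1:1) | COC=C[C@@H]1[C@H](O[Si](C)(C)C(C)(C)C)C=C[C@H](O[Si](C)(C)C(C)(C)C)[C@@]1(C)C(=O)OCC.COC=C[C@H]1[C@@H](O[Si](C)(C)C(C)(C)C)C=C[C@@H](O[Si](C)(C)C(C)(C)C)[C@]1(C)C(=O)OCC
F3 | step 3 | racemic chloromethyl ketone (10 and its enantiomer, 1:1) | COC=C[C@@H]1[C@H](O[Si](C)(C)C(C)(C)C)C=C[C@H](O[Si](C)(C)C(C)(C)C)[C@@]1(C)C(=O)CCl.COC=C[C@H]1[C@@H](O[Si](C)(C)C(C)(C)C)C=C[C@@H](O[Si](C)(C)C(C)(C)C)[C@]1(C)C(=O)CCl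
F4 | step 3 | diastereomeric chlorohydrin (1R, enantiomeric ring) | COC=C[C@H]1[C@@H](O[Si](C)(C)C(C)(C)C)C=C[C@@H](O[Si](C)(C)C(C)(C)C)[C@]1(C)[C@@H](O)CCl
F5 | step 3 | diastereomeric epoxide (1R, enantiomeric ring) | COC=C[C@H]1[C@@H](O[Si](C)(C)C(C)(C)C)C=C[C@@H](O[Si](C)(C)C(C)(C)C)[C@]1(C)[C@@H]2CO2
F6 | step 5 | neopentyl alcohol (C1 CH2OH) | COC=C[C@@H]1[C@H](O[Si](C)(C)C(C)(C)C)C=C[C@H](O[Si](C)(C)C(C)(C)C)[C@@]1(C)CO
F7 | step 5 | C1 aldehyde | COC=C[C@@H]1[C@H](O[Si](C)(C)C(C)(C)C)C=C[C@H](O[Si](C)(C)C(C)(C)C)[C@@]1(C)C=O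
F8 | step 5 | chlorohydrin, mixture of C1 epimers | COC=C[C@@H]1[C@H](O[Si](C)(C)C(C)(C)C)C=C[C@H](O[Si](C)(C)C(C)(C)C)[C@@]1(C)C(O)CCl
F9 | step 12 | bis-enal (C4=C15 and C11=C13 in place, C8=C9 alkene) | O=CC(=C)[C@@H]1[C@H](OC(=O)C(C)C)[C@H](C(=C)C=O)C=C[C@@]1(C)[C@@H]2CO2
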